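**Retrosynthetic overview**
- Last bond: catalyst-controlled dearomative C-prenylation at the methyl-bearing carbon of an aromatic acylphloroglucinol. Before it: the benzylic CH2–aryl bond, by reductive alkylation of 3-methylphlorisobutyrophenone with a β-hydroxy cyclopentanecarbaldehyde.
- Cyclopentane: formal [3+2] cycloaddition in which the strained C–C σ-bond of cyclopropyl methyl ketone adds across C5=C6 of (S)-2-tert-butyl-6-methyl-1,3-dioxin-4-one. The ring CH2 bonds to the future carbinol carbon; the acetyl-bearing CH bonds to the carbon that will carry the benzylic CH2.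
- Enabling feature: on the cyclopentane the tertiary C–OH carbon and the neighbouring CH carrying the benzylic CH2 hold O and C cis, so they are C6 and C5 of a cis-fused 1,3-dioxan-4-one (a masked acetoacetate). The remaining ring CH2–CH2–CH(isopropenyl) is a ring-opened acetylcyclopropane (acetyl becomes isopropenyl by methylenation).
- Ring order: temporary dioxinone ring (carries the controlling acetal centre), then cyclopentane (key step, three stereocentres), then dioxanone opened by hydride, then aromatic ring attached, then six-membered ring dearomatised last.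

Key step: step 3

Remark 1: radicals are assumed to attack the dioxinone anti to tert-butyl, as cuprates and hydrogen do; on that basis the (S)-acetal is the enantiomer that leads to the target.
Remark 2: the target is a β-triketone drawn as one enol tautomer; the route should give the tautomeric mixture this array adopts.
Remark 3: the enantiomer of the diphosphine ligand that gives the (6R) product in step 10 would be chosen by trial.

Step 1
Reactants: 1 (S)-3-hydroxybutanoic acid; 2 pivalaldehyde
Product: 3 (2S,6S)-2-tert-butyl-6-methyl-1,3-dioxan-4-one (cis)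
Conditions: TsOH (cat.), CH2Cl2, reflux, Dean–Stark; recrystallisation
Reagents that add atoms: none
Why: Acid-catalysed acetalisation of the β-hydroxy acid under thermodynamic control places tert-butyl and methyl both equatorial, so the existing (S)-carbinol centre sets the acetal centre cis, and crystallisation should remove the minor trans isomer.

Step 2
Reactants: 3 (2S,6S)-2-tert-butyl-6-methyl-1,3-dioxan-4-one
Product: 5 (2S)-2-tert-butyl-6-methyl-4H-1,3-dioxin-4-one, via 6-bromo-1,3-dioxan-4-one 4 (not isolated)
Conditions: NBS, AIBN (cat.), CCl4, reflux; then Et3N, 0 °C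
Reagents that add atoms: none
Why: Radical bromination (Wohl–Ziegler type) at the tertiary α-oxygenated C6–H followed by base-induced loss of HBr should give the conjugated enol ether, which erases C6 and leaves the acetal carbon as the only stereocentre.

Step 3
Reactants: 5 (2S)-2-tert-butyl-6-methyl-4H-1,3-dioxin-4-one; 6 cyclopropyl methyl ketone
Product: 7 (2S,4aS,5R,7aR)-5-acetyl-2-tert-butyl-7a-methylhexahydro-4H-cyclopenta[d][1,3]dioxin-4-one (cis-fused; tert-butyl, 7a-methyl and 4a-H on one face; acetyl trans to the lactone carbonyl)
Conditions: SmI2 (20 mol%), Sm metal (20 mol%), THF (0.4 M in each partner), 55 °C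
Reagents that add atoms: none
Why: Proposed new method: SmI2 transfers an electron to the carbonyl of 6, the ketyl opens its three-membered ring (strain release) to a trivalent-samarium enolate carrying a primary γ-radical, this nucleophilic radical adds to C6 of 5 (first new bond), and the resulting α-acyl radical at C5 attacks the enolate carbon (second new bond) to give a ketyl that returns the electron to samarium, so that the two partners combine one to one with no atom lost. The closest known reaction type is the SmI2-catalysed formal [3+2] cycloaddition of alkyl cyclopropyl ketones with alkenes and alkynes, and the closest precedent for bond formation at C6 of this dioxinone is the conjugate addition of cuprates, which builds the same oxygenated quaternary carbon. The cyclopentane closes by 5-exo-trig radical addition onto the enolate carbon, and the 6/5 ring fusion can only be cis because the three-carbon tether is anchored at C6. The quaternary carbinol carbon should be set by attack anti to the acetal tert-butyl group, the ring-fusion CH by the cis-fusion constraint, and the acetyl-bearing carbon by closure with the acetyl on the convex face, the isomer also favoured at equilibrium through enolisation. The step needs attack at C6 and not C5, and reduction of the ketone and not the dioxinone; the first should be secured by polarity matching of a nucleophilic alkyl radical with the β-carbon of a samarium-bound vinylogous carbonate, the second by inner-sphere reduction of the more Lewis-basic ketone and by the β-alkoxy group that makes the enoate hard to reduce.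

Step 4
Reactants: 7 (2S,4aS,5R,7aR)-5-acetyl-2-tert-butyl-7a-methylhexahydro-4H-cyclopenta[d][1,3]dioxin-4-one
Product: 8 (2S,4aS,5R,7aR)-2-tert-butyl-7a-methyl-5-(prop-1-en-2-yl)hexahydro-4H-cyclopenta[d][1,3]dioxin-4-one
Conditions: Ph3PCH3Br (1.5 equiv), KOtBu (1.4 equiv), THF, 0 °C to rt
Reagents that add atoms: methyltriphenylphosphonium bromide, C[P+](c1ccccc1)(c1ccccc1)c1ccccc1.[Br-]
Why: Wittig methylenation of the methyl ketone, which should react far faster with the non-stabilised ylide than the hindered lactone carbonyl, while the α-stereocentre, if it enolises, returns to the more stable convex-face arrangement.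

Step 5
Reactants: 8 (2S,4aS,5R,7aR)-2-tert-butyl-7a-methyl-5-(prop-1-en-2-yl)hexahydro-4H-cyclopenta[d][1,3]dioxin-4-one
Product: 9 (1R,2R,3R)-2-(hydroxymethyl)-1-methyl-3-(prop-1-en-2-yl)cyclopentan-1-ol
Conditions: LiAlH4, THF, 0 °C to rt; aqueous NaOH work-up
Reagents that add atoms: none
Why: Hydride reduction of the acylal-type lactone releases a hemiacetal that collapses to pivalaldehyde and the tertiary alkoxide, both aldehydes are reduced further, and the auxiliary should leave as neopentyl alcohol without any stereocentre being touched.

Step 6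
Reactants: 9 (1R,2R,3R)-2-(hydroxymethyl)-1-methyl-3-(prop-1-en-2-yl)cyclopentan-1-ol
Product: 10 (1S,2R,5R)-2-hydroxy-2-methyl-5-(prop-1-en-2-yl)cyclopentane-1-carbaldehyde
Conditions: TEMPO (10 mol%), PhI(OAc)2 (1.1 equiv), CH2Cl2, rt; used without storage
Reagents that add atoms: none
Why: Oxoammonium (TEMPO) oxidation is selective for the primary alcohol, cannot oxidise the tertiary one, and runs under nearly neutral conditions under which the β-hydroxy aldehyde should neither dehydrate nor undergo retro-aldol cleavage.

Step 7
Reactants: 11 2-methylbenzene-1,3,5-triol; 12 2-methylpropanoyl chloride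
Product: 13 2-methyl-1-(2,4,6-trihydroxy-3-methylphenyl)propan-1-one
Conditions: AlCl3 (3.5 equiv), PhNO2, 60 °C; aqueous HCl work-up
Reagents that add atoms: none
Why: Friedel–Crafts acylation of the electron-rich triol at one of its two equivalent free positions gives a product that is deactivated towards a second acylation.

Step 8
Reactants: 10 (1S,2R,5R)-2-hydroxy-2-methyl-5-(prop-1-en-2-yl)cyclopentane-1-carbaldehyde; 13 2-methyl-1-(2,4,6-trihydroxy-3-methylphenyl)propan-1-one
Product: 15 1-(2,4,6-trihydroxy-3-{[(1S,2R,5R)-2-hydroxy-2-methyl-5-(prop-1-en-2-yl)cyclopentyl]methyl}-5-methylphenyl)-2-methylpropan-1-one, via ortho-quinone methide 14 (not isolated)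
Conditions: L-proline (20 mol%), Hantzsch ester (diethyl 2,6-dimethyl-1,4-dihydropyridine-3,5-dicarboxylate, 1.2 equiv), CH2Cl2/EtOH, rt
Reagents that add atoms: none
Why: Three-component reductive alkylation, in which amine-catalysed Knoevenagel-type condensation at the only free ring carbon gives the ortho-quinone methide 14 that the Hantzsch ester should reduce by conjugate hydride transfer, while the aldehyde α-carbon already holds the thermodynamically preferred all-trans arrangement so that reversible enamine formation cannot erode it.

Step 9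
Reactants: 16 3-methylbut-2-en-1-ol
Product: 17 methyl 3-methylbut-2-en-1-yl carbonate
Conditions: ClCO2Me, pyridine, CH2Cl2, 0 °C
Reagents that add atoms: methyl chloroformate, COC(=O)Cl
Why: Acylation of the primary allylic alcohol with a chloroformate gives the carbonate that ionises readily with zerovalent palladium.

Step 10
Reactants: 15 1-(2,4,6-trihydroxy-3-{[(1S,2R,5R)-2-hydroxy-2-methyl-5-(prop-1-en-2-yl)cyclopentyl]methyl}-5-methylphenyl)-2-methylpropan-1-one; 17 methyl 3-methylbut-2-en-1-yl carbonate (1.0 equiv)
Product: 18 (6R)-3,5-dihydroxy-4-{[(1S,2R,5R)-2-hydroxy-2-methyl-5-(prop-1-en-2-yl)cyclopentyl]methyl}-6-methyl-6-(3-methylbut-2-en-1-yl)-2-(2-methylpropanoyl)cyclohexa-2,4-dien-1-one (target)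
Conditions: Pd2(dba)3 (2.5 mol%), DACH-phenyl ligand [trans-N,N'-bis(2-diphenylphosphinobenzoyl)cyclohexane-1,2-diamine, 7.5 mol%; enantiomer chosen for 6R], THF, 0 °C to rt; work-up at pH 4–5
Reagents that add atoms: none
Why: Tsuji–Trost allylation with dearomatisation (asymmetric allylic alkylation of a phenoxide through carbon), in which methoxide released on ionisation deprotonates the triol, the methyl-bearing ring carbon attacks the unsubstituted terminus of the π-prenyl palladium complex in preference to the more hindered carbon carrying the cyclopentylmethyl group, and the chiral ligand pocket, not the remote cyclopentane stereocentres, should select the face and set the quaternary centre as R.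

**Compound list**
1 | (S)-3-hydroxybutanoic acid | C[C@H](O)CC(=O)O | starting material
2 | pivalaldehyde | CC(C)(C)C=O | starting material
3 | (2S,6S)-2-tert-butyl-6-methyl-1,3-dioxan-4-one | C[C@H]1CC(=O)O[C@@H](C(C)(C)C)O1 | intermediate
4 | (2R)-6-bromo-2-tert-butyl-6-methyl-1,3-dioxan-4-one (C6 configuration not defined) | CC1(Br)CC(=O)O[C@@H](C(C)(C)C)O1 | intermediate
5 | (2S)-2-tert-butyl-6-methyl-4H-1,3-dioxin-4-one | CC1=CC(=O)O[C@@H](C(C)(C)C)O1 | intermediate
6 | cyclopropyl methyl ketone | CC(=O)C1CC1 | starting material
7 | (2S,4aS,5R,7aR)-5-acetyl-2-tert-butyl-7a-methylhexahydro-4H-cyclopenta[d][1,3]dioxin-4-one | CC(=O)[C@@H]1CC[C@@]2(C)O[C@H](C(C)(C)C)OC(=O)[C@@H]12 | intermediate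
8 | (2S,4aS,5R,7aR)-2-tert-butyl-7a-methyl-5-(prop-1-en-2-yl)hexahydro-4H-cyclopenta[d][1,3]dioxin-4-one | C=C(C)[C@@H]1CC[C@@]2(C)O[C@H](C(C)(C)C)OC(=O)[C@@H]12 | intermediate
9 | (1R,2R,3R)-2-(hydroxymethyl)-1-methyl-3-(prop-1-en-2-yl)cyclopentan-1-ol | C=C(C)[C@@H]1CC[C@@](C)(O)[C@H]1CO | intermediate
10 | (1S,2R,5R)-2-hydroxy-2-methyl-5-(prop-1-en-2-yl)cyclopentane-1-carbaldehyde | C=C(C)[C@@H]1CC[C@@](C)(O)[C@H]1C=O | intermediate
11 | 2-methylbenzene-1,3,5-triol | Cc1c(O)cc(O)cc1O | starting material
12 | 2-methylpropanoyl chloride | CC(C)C(=O)Cl | starting material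
13 | 2-methyl-1-(2,4,6-trihydroxy-3-methylphenyl)propan-1-one | CC(C)C(=O)c1c(O)cc(O)c(C)c1O | intermediate
14 | ortho-quinone methide from 10 and 13 (alkene geometry not defined) | C=C(C)[C@@H]1CC[C@@](C)(O)[C@H]1C=C1C(=O)C(C)=C(O)C(C(=O)C(C)C)=C1O | intermediate
15 | 1-(2,4,6-trihydroxy-3-{[(1S,2R,5R)-2-hydroxy-2-methyl-5-(prop-1-en-2-yl)cyclopentyl]methyl}-5-methylphenyl)-2-methylpropan-1-one | C=C(C)[C@@H]1CC[C@@](C)(O)[C@H]1Cc1c(O)c(C)c(O)c(C(=O)C(C)C)c1O | intermediate
16 | 3-methylbut-2-en-1-ol | CC(C)=CCO | starting material
17 | methyl 3-methylbut-2-en-1-yl carbonate | COC(=O)OCC=C(C)C | intermediate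
18 | (6R)-3,5-dihydroxy-4-{[(1S,2R,5R)-2-hydroxy-2-methyl-5-(prop-1-en-2-yl)cyclopentyl]methyl}-6-methyl-6-(3-methylbut-2-en-1-yl)-2-(2-methylpropanoyl)cyclohexa-2,4-dien-1-one | C=C(C)[C@@H]1CC[C@@](C)(O)[C@H]1CC1=C(O)[C@@](C)(CC=C(C)C)C(=O)C(C(=O)C(C)C)=C1O | target

**Step count**
Total steps: 10. Longest linear sequence: 8 (steps 1–6, 8, 10).

**Steps most likely to fail**

Step 3 (proposed new method). The ring-opened γ-radical may add too slowly to the fully substituted C6, so that hydrogen abstraction from solvent and loss of the divalent samarium catalyst outrun the cycloaddition; attack at C5 or on the tert-butyl face would erode regio- and facial selectivity. The fallback uses known chemistry, sets out from 5 and rejoins the route at 8. Conjugate addition of lithium bis(4-methylpent-3-en-1-yl)cuprate (from 5-bromo-2-methylpent-2-ene, t-BuLi, CuI; Et2O, −78 °C) anti to tert-butyl should give (2S,6R)-2-tert-butyl-6-methyl-6-(4-methylpent-3-en-1-yl)-1,3-dioxan-4-one F1. Allylic oxidation of the E-methyl group (SeO2 cat., t-BuOOH, CH2Cl2) should give (2S,6R)-2-tert-butyl-6-[(3E)-5-hydroxy-4-methylpent-3-en-1-yl]-6-methyl-1,3-dioxan-4-one F2. ClCO2Me/pyridine should give (2S,6R)-2-tert-butyl-6-[(3E)-5-(methoxycarbonyloxy)-4-methylpent-3-en-1-yl]-6-methyl-1,3-dioxan-4-one F3. LiHMDS followed by Pd(PPh3)4 (THF, −78 to 0 °C) should then close the cyclopentane by intramolecular Tsuji–Trost alkylation of the lactone enolate at the allyl terminus nearer the ring, which forms the isopropenyl group directly and gives 8.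

Step 10. Dearomative prenylation may suffer from attack through the carbon carrying the cyclopentylmethyl group or through oxygen, from over-alkylation, or from weak catalyst control over the face of the planar nucleophile. The fallback sets out from 15 and rejoins at 18. Classical alkylative dearomatisation (prenyl bromide, NaOMe, MeOH, 0 °C) gives up catalyst control and should give 18 together with its epimer at the ring quaternary carbon, (6S)-3,5-dihydroxy-4-{[(1S,2R,5R)-2-hydroxy-2-methyl-5-(prop-1-en-2-yl)cyclopentyl]methyl}-6-methyl-6-(3-methylbut-2-en-1-yl)-2-(2-methylpropanoyl)cyclohexa-2,4-dien-1-one F4. The two diastereomers would be separated by preparative HPLC.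

Step 8. The β-hydroxy aldehyde may be lost by dehydration or retro-aldol cleavage under amine catalysis, or by fragmentation at the quinone methide stage before hydride transfer. The fallback masks the tertiary alcohol, sets out from 9 and rejoins at 15. TESOTf/2,6-lutidine should give the bis(triethylsilyl) ether of diol 9 F5. Swern oxidation should convert the primary silyl ether directly into the aldehyde and leave the tertiary one, giving the O-triethylsilyl ether of aldehyde 10 F6. The same reductive alkylation with 13 should give the tertiary O-triethylsilyl ether of 15 F7, and TBAF buffered with AcOH should release 15.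

**Further compounds**
F1 | step 3 | (2S,6R)-2-tert-butyl-6-methyl-6-(4-methylpent-3-en-1-yl)-1,3-dioxan-4-one | CC(C)=CCC[C@]1(C)CC(=O)O[C@@H](C(C)(C)C)O1
F2 | step 3 | (2S,6R)-2-tert-butyl-6-[(3E)-5-hydroxy-4-methylpent-3-en-1-yl]-6-methyl-1,3-dioxan-4-one | OC/C(C)=C/CC[C@]1(C)CC(=O)O[C@@H](C(C)(C)C)O1
F3 | step 3 | (2S,6R)-2-tert-butyl-6-[(3E)-5-(methoxycarbonyloxy)-4-methylpent-3-en-1-yl]-6-methyl-1,3-dioxan-4-one | COC(=O)OC/C(C)=C/CC[C@]1(C)CC(=O)O[C@@H](C(C)(C)C)O1
F4 | step 10 | (6S)-epimer of 18 at the ring quaternary carbon | C=C(C)[C@@H]1CC[C@@](C)(O)[C@H]1CC1=C(O)[C@](C)(CC=C(C)C)C(=O)C(C(=O)C(C)C)=C1O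
F5 | step 8 | bis(triethylsilyl) ether of diol 9 | C=C(C)[C@@H]1CC[C@@](C)(O[Si](CC)(CC)CC)[C@H]1CO[Si](CC)(CC)CC
F6 | step 8 | O-triethylsilyl ether of aldehyde 10 | C=C(C)[C@@H]1CC[C@@](C)(O[Si](CC)(CC)CC)[C@H]1C=O
F7 | step 8 | tertiary O-triethylsilyl ether of 15 | C=C(C)[C@@H]1CC[C@@](C)(O[Si](CC)(CC)CC)[C@H]1Cc1c(O)c(C)c(O)c(C(=O)C(C)C)c1O
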